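The data come from a simulation from invented constants; scatter was added.

The reagent was where I started when the choice lay between a hot flask and a cool one with the same charges.

| flask | substrate | reagent | temperature | remark | time |
|---|---|---|---|---|---|
| alpha | 3.4 mM | 5 mM | 98 °C | run made earlier |  |
| epsilon | 7.5 mM | 5 mM | 114 °C | run made earlier |  |
| midnight | 5.0 mM | 5.00 mM | 120 °C |  | 2.0 min |
| noon | 5.0 mM | 5.00 mM | 90 °C |  | 2.0 min |

alpha run (percent of the substrate charged)

| time / min | first product / % | substrate / % |
|---|---|---|
| 0.667 | 12.2 | 20.9 |
| 1.33 | 16.2 | 16.5 |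
| 2.00 | 17.7 | 14.3 |
| 2.50 | 18.5 | 11.6 |
| 3.00 | 18.9 | 11.4 |
| 4.00 | 20.3 | 8.0 |

epsilon run (percent of the substrate charged)

| time / s | first product / % | substrate / % |
|---|---|---|
| 10.0 | 7.8 | 34.5 |
| 15.0 | 10.2 | 32.6 |
| 25.0 | 12.0 | 27.6 |
| 40.0 | 12.7 | 25.4 |
| 60.0 | 13.1 | 24.5 |
| 80.0 | 13.0 | 24.2 |

(scatter of a reading: 0.5 percentage points)



- which flask leads in amount of first product, in percent of the substrate charged ("all alike" within 1.5 percentage points) (midnight / noon / all alike)
- how much first product is there at the end, in percent of the substrate charged: midnight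
- how much first product is there at the end, in percent of the substrate charged: noon

From 60.0 s to 80.0 s the epsilon run stood still: first product read 13.1 % and then 13.0 %, a step smaller than the scatter of 0.5 percentage points, and substrate stayed near 24.2 %. With substrate still there, I took reagent for the limiting reagent of the epsilon flask and froze one number: the [first product] at the stall per [reagent] charged, which I call the reagent yield, 0.196. Midnight and noon charge [reagent] equal to [substrate], so I reckoned a stall of the same kind in either flask at 19.6 % of the substrate charged.

Midnight runs hotter than epsilon, so I expected it at that figure by 2.0 min. Noon runs colder than alpha, whose first product was still rising after 2.00 min. The reagent yield of alpha at that time, 0.120, put noon at 12.0 %. So I chose midnight, with a lead of 7.6 points, more than the margin of 1.5 points.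

The forecast chose midnight too, with 14 % against 10 %: “Midnight leads, though modestly”. Both its figures lie below mine.

The flasks gave 15.8 % for midnight and 14.8 % for noon, a gap of 1 point, inside the margin, so the answer is all alike.

    reagent + first product → double product + by-product (k = 0.690 L mol⁻¹ s⁻¹, Ea = 77.0 kJ mol⁻¹)
    first product ⇌ isomer of the product (K = 0.320, k = 0.00600 s⁻¹, Ea = 90.0 kJ mol⁻¹, ΔH = −26.0 kJ mol⁻¹)
    substrate + reagent → first product + by-product (k = 2.60 L mol⁻¹ s⁻¹, Ea = 41.0 kJ mol⁻¹)
    substrate ⇌ dormant form (K = 3.10, k = 0.450 s⁻¹, Ea = 99.0 kJ mol⁻¹, ΔH = −46.0 kJ mol⁻¹)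
    reagent + other mono adduct → double product + by-product (k = 5.80 L mol⁻¹ s⁻¹, Ea = 58.0 kJ mol⁻¹)
    substrate + reagent → other mono adduct + by-product (k = 2.30 L mol⁻¹ s⁻¹, Ea = 68.0 kJ mol⁻¹)
    (constants at 90 °C)

Midnight ended with reagent at 0.685 % of its charge and a reagent yield of 0.158, lower than the frozen 0.196. The neighbour of midnight with 12 mM of substrate takes the same reckoning: the frozen yield on its charge gives 8.16 % of the substrate charged. That neighbour held reagent at 0 % of its charge after 2.00 min, and its first product stood at 9.35 %.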